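Take the leftover first. East keeps 67% of its substrate at 6.00 h, and south keeps 71% at 6.00 h.

| setting | south | east | flask |
|---|---|---|---|
| substrate | 0.042 M | 0.042 M | 0.042 M |
| partner | 1.5 equiv | 1.5 equiv | 1.50 equiv |
| scavenger | 0.80 equiv | 0.80 equiv | 0.800 equiv |
| initiator | 0.65 mol% | 0.98 mol% | 1.3 mol% |
| remark | run made earlier | run made earlier |  |
| time |  |  | 10 h |

- south (time / h: substrate / %, target / %): 0.833: 93, 4; 2.00: 89, 13; 4.00: 77, 22; 6.00: 71, 30
- east (time / h: substrate / %, target / %): 0.500: 97, 4; 1.00: 91, 7; 2.50: 81, 15; 6.00: 67, 34

(scatter of a reading: 2 percentage points)

1. part of the substrate that has reacted at 10 h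
2. share of the unused partner that is free and not bound as idle adduct, at 10 h

- what is said of released group includes idle adduct
- candidate steps: first chain carrier -> ended carrier; initiator -> 2 initiating radical; partner + first chain carrier -> target + second chain carrier; partner + released group <-> idle adduct; scavenger + released group -> scavenged by-product; partner -> decomposed reagent; substrate + second chain carrier -> released group + first chain carrier; substrate + initiating radical -> capped initiator + first chain carrier; 2 second chain carrier -> ended chains
- the earlier runs do not show how much of partner is bound; that part of a forecast is a guess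

Turn each leftover into a rate. Define the leftover rate as the logarithm of charge over leftover, per hour, a pseudo-first-order constant. East reads 0.0667 h⁻¹. That reading is 1.17 times south's, on a root of the loading ratio of 1.23. The scatter allows that match, so I let the rate follow the root of the initiator present, with equivalents held. Scaled from east to the flask, my reckoning gives 53.6% reacted at 10 h.

The forecast stands lower, at 53% reacted and 88% of the unused partner free: “so initiator or partner is probably fading”.

The flask gives 51.9% reacted and 97.3% of the unused partner free.

    first chain carrier → ended carrier (k = 0.110 s⁻¹)
    initiator → 2 initiating radical (k = 1.90 × 10⁻⁵ s⁻¹)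
    partner + first chain carrier → target + second chain carrier (k = 630 L mol⁻¹ s⁻¹)
    partner + released group ⇌ idle adduct, settled at all times (K = 5.40 L mol⁻¹)
    scavenger + released group → scavenged by-product (k = 0.00380 L mol⁻¹ s⁻¹)
    partner → decomposed reagent (k = 3.30 × 10⁻⁵ s⁻¹)
    substrate + second chain carrier → released group + first chain carrier (k = 1500 L mol⁻¹ s⁻¹)
    substrate + initiating radical → capped initiator + first chain carrier (k = 13000 L mol⁻¹ s⁻¹)
    2 second chain carrier → ended chains (k = 3.00 × 10⁷ L mol⁻¹ s⁻¹)

Watch the partner in the flask. At 10.0 h it goes to decomposed reagent 1.0 times as fast as to target, and 13% of its charge is left unbound, less than the 53% of the scavenger's charge. The scaled leftover rate leaves 46.4% of the flask's substrate, and 48% is found. Now take a neighbour flask with 0.17 M substrate, same equivalents, loading and time. Carried past the one substrate strength of the runs, the root of its initiator present gives 78.7% reacted, and that neighbour flask reacts 80.0%.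

(The runs were generated by integration for substances that don't exist; noise was put on by code.)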